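**Strategy.** Everything rests on reading the two prenyl C–C bonds and the dimethylpyran as sigmatropic images of three phenol ethers: C8 of ring A lies para to O5, C2' of ring B ortho to O3', and C5' ortho to O4', the pyran oxygen. One heating of a (2S)-flavanone carrying a 5-O-prenyl, a 3'-O-(1,1-dimethylallyl) and a 4'-O-(1,1-dimethylpropargyl) ether, under europium catalysis, should move all three C5 units from oxygen to C8, C2' and C5' and close the chromene ring. The precursor comes from a chalcone, assembled by aldol condensation of two simple benzenes and cyclised by an enantioselective oxa-Michael addition that sets C2.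

Key step: step 8

Assumption: of the quinine- and quinidine-derived thioureas, the one that gives the 2S flavanone is fixed by the first analysis, and the route is written for it.

Step 1
Reactants: 1 2,4,6-trihydroxyacetophenone
Product: 2 2,6-dihydroxy-4-(methoxymethoxy)acetophenone
Conditions: MOMCl (1.05 equiv), iPr2NEt (1.2 equiv), CH2Cl2–THF, 0 °C
Reagents that add atoms: chloromethyl methyl ether (MOMCl), COCCl
Why: Williamson-type O-alkylation with the highly reactive chloromethyl ether: the hydroxyl para to the acetyl group is the most acidic and the only one not engaged with the carbonyl group, so one equivalent of MOMCl under amine base should etherify it ahead of the two chelated ortho hydroxyls.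

Step 2
Reactants: 2 2,6-dihydroxy-4-(methoxymethoxy)acetophenone; 3 prenyl bromide (1-bromo-3-methylbut-2-ene)
Product: 4 2-hydroxy-4-(methoxymethoxy)-6-(3-methylbut-2-enyloxy)acetophenone
Conditions: K2CO3 (1.5 equiv), acetone, rt to 50 °C
Reagents that add atoms: none
Why: Williamson ether synthesis (SN2 displacement of the primary allylic bromide by phenoxide) at one of the two equivalent ortho hydroxyls; the hydroxyl that remains is held in a strong six-membered hydrogen bond to the carbonyl oxygen, which should stop the alkylation at the mono-ether.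

Step 3
Reactants: 5 4-fluoro-3-hydroxybenzaldehyde; 6 2-methylbut-3-yn-2-ol
Product: 8 4-fluoro-3-(2-methylbut-3-yn-2-yloxy)benzaldehyde, via 2-methylbut-3-yn-2-yl trifluoroacetate 7 (not isolated)
Conditions: 6, (CF3CO)2O, DBU, MeCN, −5 °C; then 5, DBU, CuCl2 (1 mol%), MeCN, −5 to 0 °C
Reagents that add atoms: none
Why: Copper-catalysed propargylic O-alkylation of a phenol: the terminal alkyne of ester 7 gives a copper acetylide that expels trifluoroacetate to form a copper allenylidene-type electrophile, which the phenoxide of 5 captures at the tertiary carbon at 0 °C, far below the temperature at which aryl propargyl ethers rearrange.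

Step 4
Reactants: 8 4-fluoro-3-(2-methylbut-3-yn-2-yloxy)benzaldehyde
Product: 9 4-fluoro-3-(2-methylbut-3-en-2-yloxy)benzaldehyde
Conditions: H2 (1 atm), Lindlar catalyst (Pd on CaCO3, poisoned with Pb(OAc)2), quinoline, EtOAc, rt, stopped after one equivalent of H2
Reagents that add atoms: none
Why: Lindlar semihydrogenation: the lead- and quinoline-poisoned palladium surface adds one equivalent of hydrogen to the terminal alkyne and releases the alkene before it is reduced further, while the aldehyde, the aryl fluoride and the tertiary allylic C–O bond are left alone under these mild conditions.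

Step 5
Reactants: 9 4-fluoro-3-(2-methylbut-3-en-2-yloxy)benzaldehyde; 6 2-methylbut-3-yn-2-ol
Product: 11 3-(2-methylbut-3-en-2-yloxy)-4-(2-methylbut-3-yn-2-yloxy)benzaldehyde, via potassium 2-methylbut-3-yn-2-olate 10 (not isolated)
Conditions: 6 (3 equiv), KN(SiMe3)2 (2 equiv), THF, 0 °C; then 9, DMF, 0 °C to rt; concentrated below 30 °C
Reagents that add atoms: none
Why: Nucleophilic aromatic substitution by addition–elimination: the fluoride para to the formyl group is displaced through a Meisenheimer adduct by the tertiary alkoxide 10, excess free alcohol keeps the alkyne C–H protonated so that acetylide addition to the aldehyde is held back, and room temperature is far below the onset of the Claisen shift of the neighbouring 1,1-dimethylallyl ether.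

Step 6
Reactants: 4 2-hydroxy-4-(methoxymethoxy)-6-(3-methylbut-2-enyloxy)acetophenone; 11 3-(2-methylbut-3-en-2-yloxy)-4-(2-methylbut-3-yn-2-yloxy)benzaldehyde
Product: 13 (E)-1-[2-hydroxy-4-(methoxymethoxy)-6-(3-methylbut-2-enyloxy)phenyl]-3-[3-(2-methylbut-3-en-2-yloxy)-4-(2-methylbut-3-yn-2-yloxy)phenyl]prop-2-en-1-one, via aldol adduct 12 (not isolated)
Conditions: KOH (5 equiv), EtOH, 0 °C to rt; cold aq. NH4Cl/AcOH to pH 6
Reagents that add atoms: none
Why: Claisen–Schmidt condensation: the enolate of methyl ketone 4 adds to the non-enolisable aldehyde 11 and the aldol adduct 12 loses water by an E1cB pathway to the conjugated E-enone, while the strongly basic medium keeps the product as the ring-open 2'-phenoxide and leaves the MOM, allyl and propargyl ethers untouched.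

Step 7
Reactants: 13 (E)-chalcone carrying the three O-C5 ethers and the MOM ether
Product: 14 (2S)-7-(methoxymethoxy)-5-(3-methylbut-2-enyloxy)-2-[3-(2-methylbut-3-en-2-yloxy)-4-(2-methylbut-3-yn-2-yloxy)phenyl]chroman-4-one
Conditions: quinine- or quinidine-derived 3,5-bis(trifluoromethyl)phenyl thiourea (10 mol%, pseudoenantiomer chosen for 2S), PhMe, 0 °C
Reagents that add atoms: none
Why: Organocatalytic enantioselective intramolecular oxa-Michael addition (6-endo-trig closure of ring C): the quinuclidine nitrogen activates the 2'-hydroxyl while the thiourea hydrogen-bonds the enone carbonyl, so that the phenol oxygen is delivered inside the chiral pocket to the Si face of the β-carbon and the C2 stereocentre is set as S by catalyst control, the 6'-alkoxy group biasing the equilibrium towards the closed flavanone.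

Step 8
Reactants: 14 (2S)-flavanone triether
Product: 23 (2S)-5-hydroxy-2-[8-hydroxy-2,2-dimethyl-7-(3-methylbut-2-enyl)-2H-chromen-6-yl]-7-(methoxymethoxy)-8-(3-methylbut-2-enyl)chroman-4-one, via C6 dienone 15 (not isolated), via C8 dienone 16 (not isolated), via ring A rearranged diether 17 (not isolated), via ring B dienone 18 (not isolated), via doubly rearranged propargyl ether 19 (not isolated), via allenyl dienone 20 (not isolated), via ortho-allenyl phenol 21 (not isolated), via ortho-quinone methide 22 (not isolated)
Conditions: Eu(fod)3 (fod = 6,6,7,7,8,8,8-heptafluoro-2,2-dimethyl-3,5-octanedionate; 10 mol%), degassed o-xylene, Ar, dark, 70 °C, then 110 °C, then 140 °C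
Reagents that add atoms: none
Why: Proposed new method: three thermal O-to-C transfers that are each established on their own (the europium-promoted para-Claisen–Cope rearrangement of 5-O-prenyl flavanones, the aromatic Claisen rearrangement of aryl 1,1-dimethylallyl ethers and the aryl propargyl ether to 2H-chromene rearrangement) are run in one flask on one substrate, which is reasonable because each is intramolecular, atom-neutral, driven by re-aromatisation and blind to the other two sites. At 70 °C trivalent europium held between O5 and the C4 carbonyl should speed the [3,3] shift of the prenyl ether to C6 (dienone 15), whose chair Cope [3,3] shift carries the CH2 terminus to C8 (dienone 16) before enolisation gives the chelated phenol 17; at 110 °C the 3'-O-(1,1-dimethylallyl) group should shift [3,3] with allyl inversion to C2' (dienone 18) and tautomerise to phenol 19. At 140 °C the 4'-O-propargyl group should shift [3,3] to C5' to give allenyl dienone 20, which enolises to 21 and undergoes a 1,5-hydrogen shift from the O4' hydroxyl to the central allene carbon to give the Z ortho-quinone methide 22. The dimethylpyran ring then closes by a thermal disrotatory oxa-6π electrocyclisation of 22 that forms the O4'–CMe2 bond and restores aromatic ring B. No stereocentre is created (the sp3 carbons of the dienones are lost on tautomerisation) and C2 is a bystander that the neutral, base-free medium should leave configured. Regioselectivity is the selectivity required and the substitution pattern supplies it: C2' is the only hydrogen-bearing carbon ortho to O3', C5' the only one ortho to O4', and C4a is blocked so the ring A group can leave O5 only by way of C6, where crowding of the tertiary allyl group between O5 and the O7 MOM ether favours the Cope shift to C8 over enolisation.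

Step 9
Reactants: 23 7-O-MOM ether of the target
Product: 24 (2S)-5,7-dihydroxy-2-[8-hydroxy-2,2-dimethyl-7-(3-methylbut-2-enyl)-2H-chromen-6-yl]-8-(3-methylbut-2-enyl)chroman-4-one (CNP0328260.1)
Conditions: 3 M aq. HCl, MeOH, rt, short contact; NaHCO3 quench
Reagents that add atoms: none
Why: Acid-catalysed solvolysis of the MOM acetal: protonation at the acetal oxygen releases the 7-phenol and a methoxymethyl cation that methanol captures as dimethoxymethane, and dilute acid at room temperature for a short time should spare the two prenyl groups, the chromene and the C2 centre, whose epimerisation needs base-mediated opening of ring C.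

**Compound list**

1 | 2,4,6-trihydroxyacetophenone | CC(=O)c1c(O)cc(O)cc1O | starting material
2 | 2,6-dihydroxy-4-(methoxymethoxy)acetophenone | CC(=O)c1c(O)cc(OCOC)cc1O | intermediate
3 | prenyl bromide (1-bromo-3-methylbut-2-ene) | CC(C)=CCBr | starting material
4 | 2-hydroxy-4-(methoxymethoxy)-6-(3-methylbut-2-enyloxy)acetophenone | CC(=O)c1c(O)cc(OCOC)cc1OCC=C(C)C | intermediate
5 | 4-fluoro-3-hydroxybenzaldehyde | O=Cc1ccc(F)c(O)c1 | starting material
6 | 2-methylbut-3-yn-2-ol | CC(C)(O)C#C | starting material
7 | 2-methylbut-3-yn-2-yl trifluoroacetate (formed in the flask, not isolated) | CC(C)(OC(=O)C(F)(F)F)C#C | intermediate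
8 | 4-fluoro-3-(2-methylbut-3-yn-2-yloxy)benzaldehyde | O=Cc1ccc(F)c(OC(C)(C)C#C)c1 | intermediate
9 | 4-fluoro-3-(2-methylbut-3-en-2-yloxy)benzaldehyde | O=Cc1ccc(F)c(OC(C)(C)C=C)c1 | intermediate
10 | potassium 2-methylbut-3-yn-2-olate (formed in the flask, not isolated) | CC(C)([O-])C#C.[K+] | intermediate
11 | 3-(2-methylbut-3-en-2-yloxy)-4-(2-methylbut-3-yn-2-yloxy)benzaldehyde | O=Cc1ccc(OC(C)(C)C#C)c(OC(C)(C)C=C)c1 | intermediate
12 | aldol adduct, 3-hydroxy-1-[2-hydroxy-4-(methoxymethoxy)-6-(3-methylbut-2-enyloxy)phenyl]-3-[3-(2-methylbut-3-en-2-yloxy)-4-(2-methylbut-3-yn-2-yloxy)phenyl]propan-1-one (racemic at the carbinol carbon, not isolated) | CC(C)=CCOc1cc(OCOC)cc(O)c1C(=O)CC(O)c1ccc(OC(C)(C)C#C)c(OC(C)(C)C=C)c1 | intermediate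
13 | (E)-1-[2-hydroxy-4-(methoxymethoxy)-6-(3-methylbut-2-enyloxy)phenyl]-3-[3-(2-methylbut-3-en-2-yloxy)-4-(2-methylbut-3-yn-2-yloxy)phenyl]prop-2-en-1-one (chalcone) | CC(C)=CCOc1cc(OCOC)cc(O)c1C(=O)/C=C/c1ccc(OC(C)(C)C#C)c(OC(C)(C)C=C)c1 | intermediate
14 | (2S)-7-(methoxymethoxy)-5-(3-methylbut-2-enyloxy)-2-[3-(2-methylbut-3-en-2-yloxy)-4-(2-methylbut-3-yn-2-yloxy)phenyl]chroman-4-one (flavanone triether) | C=CC(C)(C)Oc1cc([C@@H]2CC(=O)c3c(OCC=C(C)C)cc(OCOC)cc3O2)ccc1OC(C)(C)C#C | intermediate
15 | C6 dienone: ring A keto tautomer with the 1,1-dimethylallyl group on sp3 C6 (C6 unassigned, not isolated) | C=CC(C)(C)Oc1cc([C@@H]2CC(=O)C3=C(O2)C=C(OCOC)C(C(C)(C)C=C)C3=O)ccc1OC(C)(C)C#C | intermediate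
16 | C8 dienone: ring A keto tautomer with the prenyl group on sp3 C8 (C8 unassigned, not isolated) | C=CC(C)(C)Oc1cc([C@@H]2CC(=O)C3=C(O2)C(CC=C(C)C)C(OCOC)=CC3=O)ccc1OC(C)(C)C#C | intermediate
17 | ring A rearranged diether: (2S)-5-hydroxy-7-(methoxymethoxy)-8-(3-methylbut-2-enyl)-2-[3-(2-methylbut-3-en-2-yloxy)-4-(2-methylbut-3-yn-2-yloxy)phenyl]chroman-4-one (not isolated) | C=CC(C)(C)Oc1cc([C@@H]2CC(=O)c3c(O)cc(OCOC)c(CC=C(C)C)c3O2)ccc1OC(C)(C)C#C | intermediate
18 | ring B dienone: keto tautomer with the prenyl group on sp3 C2' (C2' unassigned, not isolated) | CC(C)=CCC1C(=O)C(OC(C)(C)C#C)=CC=C1[C@@H]1CC(=O)c2c(O)cc(OCOC)c(CC=C(C)C)c2O1 | intermediate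
19 | doubly rearranged propargyl ether: (2S)-5-hydroxy-2-[3-hydroxy-2-(3-methylbut-2-enyl)-4-(2-methylbut-3-yn-2-yloxy)phenyl]-7-(methoxymethoxy)-8-(3-methylbut-2-enyl)chroman-4-one (not isolated) | CC(C)=CCc1c([C@@H]2CC(=O)c3c(O)cc(OCOC)c(CC=C(C)C)c3O2)ccc(OC(C)(C)C#C)c1O | intermediate
20 | allenyl dienone: keto tautomer with the 3-methylbuta-1,2-dienyl group on sp3 C5' (C5' unassigned, not isolated) | CC(C)=CCC1=C(O)C(=O)C(C=C=C(C)C)C=C1[C@@H]1CC(=O)c2c(O)cc(OCOC)c(CC=C(C)C)c2O1 | intermediate
21 | ortho-allenyl phenol: (2S)-2-[3,4-dihydroxy-5-(3-methylbuta-1,2-dienyl)-2-(3-methylbut-2-enyl)phenyl]-5-hydroxy-7-(methoxymethoxy)-8-(3-methylbut-2-enyl)chroman-4-one (not isolated) | CC(C)=CCc1c([C@@H]2CC(=O)c3c(O)cc(OCOC)c(CC=C(C)C)c3O2)cc(C=C=C(C)C)c(O)c1O | intermediate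
22 | ortho-quinone methide of ring B, exocyclic C5' alkene Z (not isolated) | CC(C)=CCC1=C(O)C(=O)/C(=C\C=C(C)C)C=C1[C@@H]1CC(=O)c2c(O)cc(OCOC)c(CC=C(C)C)c2O1 | intermediate
23 | (2S)-5-hydroxy-2-[8-hydroxy-2,2-dimethyl-7-(3-methylbut-2-enyl)-2H-chromen-6-yl]-7-(methoxymethoxy)-8-(3-methylbut-2-enyl)chroman-4-one (7-O-MOM ether of the target) | CC(C)=CCc1c([C@@H]2CC(=O)c3c(O)cc(OCOC)c(CC=C(C)C)c3O2)cc2c(c1O)OC(C)(C)C=C2 | intermediate
24 | (2S)-5,7-dihydroxy-2-[8-hydroxy-2,2-dimethyl-7-(3-methylbut-2-enyl)-2H-chromen-6-yl]-8-(3-methylbut-2-enyl)chroman-4-one (CNP0328260.1) | CC(C)=CCc1c([C@@H]2CC(=O)c3c(O)cc(O)c(CC=C(C)C)c3O2)cc2c(c1O)OC(C)(C)C=C2 | target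

**Step count and risks**

Total step count: 9. Longest linear sequence: 7 steps (from 5 to 24 through steps 3, 4, 5, 6, 7, 8 and 9).

Steps most likely to fail:

1. Step 8 (triple sigmatropic relay). The relay may stall or leak: the C6 dienone may enolise before its Cope shift, the tertiary allyl ether may fragment instead of migrating, and long heating with a Lewis acid may open ring C and erode the C2 configuration. The fallback does the ring B shifts before the stereocentre exists and asks only the known europium reaction of the flavanone. Setting out from aldehyde 11, heating in toluene at 110 °C should give, by aromatic Claisen rearrangement, 3-hydroxy-2-(3-methylbut-2-enyl)-4-(2-methylbut-3-yn-2-yloxy)benzaldehyde F1. Further heating in o-dichlorobenzene at 160 °C should convert the propargyl ether into 8-hydroxy-2,2-dimethyl-7-(3-methylbut-2-enyl)-2H-chromene-6-carbaldehyde F2. Claisen–Schmidt condensation of F2 with ketone 4 (KOH, EtOH) should give the ring B complete chalcone F3, and the thiourea-catalysed oxa-Michael closure of step 7 should give the (2S)-5-O-prenyl flavanone F4. Eu(fod)3 in CHCl3 at 60 °C, the known para-Claisen–Cope rearrangement of 5-O-prenyl flavanones, should then move the last prenyl group to C8 and return the route at compound 23.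

2. Step 7 (enantioselective oxa-Michael addition). Facial selectivity may be poor, or enantiopurity may be lost through catalyst-mediated reversible opening of ring C. The fallback replaces asymmetric catalysis by resolution with recycling. Setting out from chalcone 13, NaOAc in EtOH at 60 °C should close ring C without stereocontrol to the racemic flavanone triether F5. Preparative HPLC on a polysaccharide chiral stationary phase should deliver compound 14, where the route is rejoined, and the (2R)-flavanone triether F6. KOH in EtOH should reopen F6 to chalcone 13 for another pass.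

3. Step 5 (SNAr with the tertiary alkoxide). Attack on the formyl group (hemiacetal formation followed by hydride transfer, or alkynylation by a small equilibrium amount of acetylide) may outrun a substitution slowed by the neighbouring tertiary ether. The fallback brings in the oxygen as a small primary alkoxide and builds the hindered O–C bond at the sp3 carbon instead. Setting out from fluoride 9, 2-(methylsulfonyl)ethanol and NaH in DMF (0 °C to rt) should give 3-(2-methylbut-3-en-2-yloxy)-4-[2-(methylsulfonyl)ethoxy]benzaldehyde F7. Without isolation, F7 should undergo E1cB elimination under the same base to 4-hydroxy-3-(2-methylbut-3-en-2-yloxy)benzaldehyde F8. Copper-catalysed propargylation of F8 with trifluoroacetate 7 (DBU, CuCl2, MeCN, 0 °C), the reaction of step 3, should then give compound 11, where the route is rejoined.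

Further compounds
F1 | step 8 | 3-hydroxy-2-(3-methylbut-2-enyl)-4-(2-methylbut-3-yn-2-yloxy)benzaldehyde | O=Cc1ccc(OC(C)(C)C#C)c(O)c1CC=C(C)C
F2 | step 8 | 8-hydroxy-2,2-dimethyl-7-(3-methylbut-2-enyl)-2H-chromene-6-carbaldehyde | O=Cc1cc2C=CC(C)(C)Oc2c(O)c1CC=C(C)C
F3 | step 8 | (E)-1-[2-hydroxy-4-(methoxymethoxy)-6-(3-methylbut-2-enyloxy)phenyl]-3-[8-hydroxy-2,2-dimethyl-7-(3-methylbut-2-enyl)-2H-chromen-6-yl]prop-2-en-1-one | CC(C)=CCOc1cc(OCOC)cc(O)c1C(=O)/C=C/c1cc2C=CC(C)(C)Oc2c(O)c1CC=C(C)C
F4 | step 8 | (2S)-2-[8-hydroxy-2,2-dimethyl-7-(3-methylbut-2-enyl)-2H-chromen-6-yl]-7-(methoxymethoxy)-5-(3-methylbut-2-enyloxy)chroman-4-one | CC(C)=CCc1c([C@@H]2CC(=O)c3c(OCC=C(C)C)cc(OCOC)cc3O2)cc2c(c1O)OC(C)(C)C=C2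
F5 | step 7 | racemic 7-(methoxymethoxy)-5-(3-methylbut-2-enyloxy)-2-[3-(2-methylbut-3-en-2-yloxy)-4-(2-methylbut-3-yn-2-yloxy)phenyl]chroman-4-one | C=CC(C)(C)Oc1cc(C2CC(=O)c3c(OCC=C(C)C)cc(OCOC)cc3O2)ccc1OC(C)(C)C#C
F6 | step 7 | (2R)-7-(methoxymethoxy)-5-(3-methylbut-2-enyloxy)-2-[3-(2-methylbut-3-en-2-yloxy)-4-(2-methylbut-3-yn-2-yloxy)phenyl]chroman-4-one | C=CC(C)(C)Oc1cc([C@H]2CC(=O)c3c(OCC=C(C)C)cc(OCOC)cc3O2)ccc1OC(C)(C)C#C
F7 | step 5 | 3-(2-methylbut-3-en-2-yloxy)-4-[2-(methylsulfonyl)ethoxy]benzaldehyde | O=Cc1ccc(OCCS(C)(=O)=O)c(OC(C)(C)C=C)c1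
F8 | step 5 | 4-hydroxy-3-(2-methylbut-3-en-2-yloxy)benzaldehyde | O=Cc1ccc(O)c(OC(C)(C)C=C)c1
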